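The earlier runs and the new flask are calculated with constants of no real substance, and the scatter is random.

The charge ratio between this flask and Sunday's run is 2.00: the flask starts from 3.0 M of substrate, Sunday's run started from 1.5 M, and the gas phase is held at 180 mM in both.

the same everywhere: gas phase 180 mM (held)
- Sunday's: substrate 1.5 M; run made earlier
- flask: substrate 3.0 M; time 3.0 h

- Sunday's (time / min: target / %, substrate / %): 1.33: 1.7, 98.9; 2.50: 4.4, 95.8; 4.00: 7.8, 92.1; 6.00: 12.0, 88.0; 10.0: 20.6, 78.5; 20.0: 40.1, 57.3

(readings scatter by 0.3 percentage points)

* time, not beyond 3.0 h, at which the flask holds most target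
* the amount of target, in percent of the substrate charged, at that time
* the first time at which target reaches 19%, in the same percent

- at the start none of the gas phase is in solution

Read Sunday's run in molar terms. While its substrate falls from 95.8% to 57.3%, the rate moves from 0.0346 M min⁻¹ before 10.0 min to 0.0318 M min⁻¹ after it, so it hardly follows the substrate. Over the whole span the readings give 0.0330 M min⁻¹, and my own assumption is that the flask keeps this molar rate. Dividing the flask's charge by it gives 1.52 h: the clearing time, how long a charge lasts at that rate.

Sunday's run has a clearing time of 45.5 min, and its last reading at 20.0 min comes earlier, so that run ends with target at 40.1% and still rising. You may run the flask for 3.0 h, twice its clearing time, so I expect its target peak inside that time, near 1.52 h, and a fall afterwards. Sunday's last reading already shows 2.6 percentage points of the charge as neither substrate nor target. At the same rate, 19% takes 0.289 h.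

The forecast puts the peak at 1.6 h with 72% of target and reaches 19% at 0.32 h, holding that “the molar rate should stay about the same”. My times differ: both are earlier.

The flask peaks at 1.38 h with 63.6% of target, and reaches 19% at 0.256 h.

    gas phase ⇌ dissolved gas, rate k1*(csat - [dissolved gas]) (kL = 0.00431 s⁻¹)
    substrate + dissolved gas → target (k = 0.0109 L mol⁻¹ s⁻¹)
    dissolved gas + target → over-reacted product (k = 8.56 × 10⁻⁴ L mol⁻¹ s⁻¹)
    target → over-reaction product (k = 8.41 × 10⁻⁵ s⁻¹)

That peak comes at 0.908 of the clearing time, with substrate still at 11.3%. The neighbouring flask left until 2.0 h stands at 1.32 clearing times, and there substrate, the limiting reagent, is down to 0.856% and target to 51.0%.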